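**Retrosynthetic overview**

1. Locants: decane chain C1–C10 as in the target name; oxane ring O1′, C2′ (quaternary, bears CH3 and C10), C3′, C4′, C5′, C6′ (CMe2). The diacetate is traced to an acetonide-protected diol whose C3 methylidene comes from a ketone; the ketone unites a C4 Grignard reagent with the Weinreb amide of (S)-glyceric acid acetonide (C1–C3, source of C2).
2. The oxane is the only ring and is closed once, at O1′–C6′: the C2′ tertiary alcohol adds to a C5′=C6′ alkene (alkoxymercuration).
3. Key disconnection: C2′–C3′ and C4′–C5′ are made in one flask from three pieces: the lithiated 2,4,6-triisopropylbenzoate of the secondary alcohol C10–C2′H(OH)–CH3, a vinylboronate (C3′=C4′) and 1-bromo-2-methylprop-1-ene (C5′, C6′ and its two methyl groups).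
4. Enabling feature: ring atom C2′ is a fully substituted carbinol carbon (O1′, CH3, C10, C3′). Its C–O bond can be carried as a C–B bond, and its bond to C3′ can be made by 1,2-migration from boron with transfer of chirality from a secondary ester. C3′–C4′ is a bare ethano bridge (a vinyl group after hydroboration), and C6′ with O1′ and two methyl groups is a masked 2-methylprop-1-enyl group.
5. C7 comes from (R)-citronellyl bromide; C2′ comes from (R)-propylene oxide, inverted once in the Mitsunobu step.

Key step: step 5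

Remark: the descriptors at the methyl-bearing chain carbon and at C2 change along the route only because substituent priorities change; no step touches these centres after they are set.

**Step 1**
Reactants: 1 (6R)-8-bromo-2,6-dimethyloct-2-ene [(R)-citronellyl bromide]; 2 (2R)-2-methyloxirane [(R)-propylene oxide]
Product: 4 (2R,6S)-6,10-dimethylundec-9-en-2-ol, via Grignard reagent 3 (not isolated)
Conditions: Mg, THF, rt; then CuI (10 mol %), 2, −30 → 0 °C
Reagents that add atoms: none
Why: Copper-catalysed Grignard opening of a terminal epoxide takes place at the CH2 terminus (SN2), so no stereocentre is formed and both the carbinol centre of 2 (R) and the methyl-bearing centre of 1 are carried into 4 unchanged in space.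

**Step 2**
Reactants: 4 (2R,6S)-6,10-dimethylundec-9-en-2-ol; 5 2,4,6-tri(propan-2-yl)benzoic acid
Product: 6 (2S,6S)-6,10-dimethylundec-9-en-2-yl 2,4,6-tri(propan-2-yl)benzoate
Conditions: PPh3, DIAD, THF, 0 °C → rt
Reagents that add atoms: none
Why: In the Mitsunobu reaction the carboxylate displaces the oxyphosphonium group by SN2, so the carbinol carbon should be inverted cleanly to (S); the hindered benzoate is the activating group that step 5 needs.

**Step 3**
Reactants: 6 (2S,6S)-6,10-dimethylundec-9-en-2-yl 2,4,6-tri(propan-2-yl)benzoate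
Product: 7 (2S,6S)-9-hydroxy-6-methylnonan-2-yl 2,4,6-tri(propan-2-yl)benzoate
Conditions: O3, CH2Cl2/MeOH, −78 °C; then NaBH4, −78 → 0 °C
Reagents that add atoms: ozone, [O-][O+]=O
Why: Ozonolysis with reductive work-up cleaves the only alkene (the hindered aryl ester is inert to ozone at −78 °C and to borohydride) and should deliver the primary alcohol at C4 directly.

**Step 4**
Reactants: 7 (2S,6S)-9-hydroxy-6-methylnonan-2-yl 2,4,6-tri(propan-2-yl)benzoate
Product: 8 (2S,6S)-6-methyl-9-{[tri(propan-2-yl)silyl]oxy}nonan-2-yl 2,4,6-tri(propan-2-yl)benzoate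
Conditions: TIPSCl, imidazole, DMF, rt
Reagents that add atoms: chlorotri(propan-2-yl)silane, CC(C)[Si](Cl)(C(C)C)C(C)C
Why: Silylation of the primary alcohol gives a triisopropylsilyl ether that should tolerate sBuLi, aqueous base, peroxide and the mercury salt used later.

**Step 5**
Reactants: 8 (2S,6S)-6-methyl-9-{[tri(propan-2-yl)silyl]oxy}nonan-2-yl 2,4,6-tri(propan-2-yl)benzoate; 9 dibutyl ethenylboronate; 10 1-bromo-2-methylprop-1-ene
Product: 15 (6S,10S)-2,6,10-trimethyl-13-{[tri(propan-2-yl)silyl]oxy}tridec-2-en-6-ol, via lithiated benzoate 11 (not isolated), via allylboronate 12 (not isolated), via B-alkyl-9-BBN adduct 13 (not isolated), via tertiary boronic acid 14 (not isolated)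
Conditions: sBuLi, TMEDA, CPME, −60 °C; 9, −60 → 45 °C; volatiles (CPME, TMEDA) off in vacuo; 9-BBN-H, THF, rt; 10, Pd(dppf)Cl2 (cat.), aq. NaOH, 50 °C; H2O2, aq. NaOH, 0 °C → rt
Reagents that add atoms: hydrogen peroxide, OO
Why: sBuLi/TMEDA, directed by the benzoate carbonyl, should remove the carbinol hydrogen of 8 with retention to give the tertiary organolithium 11, which is expected to hold its configuration at −60 °C and to add to boron of 9 with retention; in the boronate complex the vinyl group migrates from boron to C2′ anti to the departing benzoate (1,2-metallate rearrangement, inversion), which makes the C2′–C3′ bond and gives allylboronate 12. 9-BBN-H then adds to the monosubstituted alkene of 12 with boron at the terminal carbon C4′ (13), the palladium-catalysed B-alkyl Suzuki–Miyaura coupling of 13 with alkenyl bromide 10 makes the C4′–C5′ bond (14, the butyl ester being hydrolysed by the aqueous base), and alkaline hydrogen peroxide finally replaces the tertiary boron by hydroxyl with retention. The closest known reaction types are the lithiation–borylation of secondary dialkyl 2,4,6-triisopropylbenzoates with unhindered boronic esters to give tertiary boronic esters and tertiary alcohols, and the hydroboration/B-alkyl Suzuki coupling of terminal alkenes. No ring is closed in this step. The new stereocentre C2′ is controlled only by the (S) configuration of the benzoate carbon of 8 (retention, retention, inversion, retention), which should give (S) in 15, while the methyl-bearing chain centre is a spectator. The step needs site selectivity between the two C–B bonds of 13, which is secured because only the primary B-alkyl-9-BBN group transmetallates to palladium while the tertiary boronate stays inert until the peroxide is added.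

**Step 6**
Reactants: 15 (6S,10S)-2,6,10-trimethyl-13-{[tri(propan-2-yl)silyl]oxy}tridec-2-en-6-ol
Product: 16 tri(propan-2-yl){[(4S)-4-methyl-7-[(2S)-2,6,6-trimethyloxan-2-yl]heptyl]oxy}silane
Conditions: Hg(OCOCF3)2, CH2Cl2, 0 °C; then NaBH4, aq. NaOH, 0 °C
Reagents that add atoms: none
Why: In this intramolecular alkoxymercuration–demercuration the C2′ hydroxyl should open the mercurinium ion of the trisubstituted alkene at the tertiary carbon C6′ (Markovnikov, 6-endo-trig), which closes the oxane without breaking the C2′–O bond, so C2′ stays (S); borohydride then replaces mercury at C5′ by hydrogen.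

**Step 7**
Reactants: 16 tri(propan-2-yl){[(4S)-4-methyl-7-[(2S)-2,6,6-trimethyloxan-2-yl]heptyl]oxy}silane
Product: 17 (4S)-4-methyl-7-[(2S)-2,6,6-trimethyloxan-2-yl]heptan-1-ol
Conditions: TBAF, THF, rt
Reagents that add atoms: none
Why: Fluoride desilylation cleaves only the Si–O bond; the di-tertiary ether and both stereocentres are inert.

**Step 8**
Reactants: 17 (4S)-4-methyl-7-[(2S)-2,6,6-trimethyloxan-2-yl]heptan-1-ol
Product: 18 (2S)-2-[(4S)-7-bromo-4-methylheptyl]-2,6,6-trimethyloxane
Conditions: CBr4, PPh3, CH2Cl2, 0 °C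
Reagents that add atoms: tetrabromomethane, BrC(Br)(Br)Br
Why: The Appel reaction converts the primary alcohol into the bromide by SN2 displacement of the alkoxyphosphonium ion under neutral conditions that should leave the tertiary ether intact.

**Step 9**
Reactants: 19 methyl (4S)-2,2-dimethyl-1,3-dioxolane-4-carboxylate
Product: 20 (4S)-N-methoxy-N,2,2-trimethyl-1,3-dioxolane-4-carboxamide
Conditions: MeNHOMe·HCl, iPrMgCl, THF, −20 °C
Reagents that add atoms: N,O-dimethylhydroxylamine hydrochloride, CNOC.Cl
Why: Weinreb amide formation by aminolysis of the ester with the magnesium amide at low temperature should leave the α-alkoxy stereocentre (S) untouched.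

**Step 10**
Reactants: 18 (2S)-2-[(4S)-7-bromo-4-methylheptyl]-2,6,6-trimethyloxane; 20 (4S)-N-methoxy-N,2,2-trimethyl-1,3-dioxolane-4-carboxamide
Product: 22 (5S)-1-[(4S)-2,2-dimethyl-1,3-dioxolan-4-yl]-5-methyl-8-[(2S)-2,6,6-trimethyloxan-2-yl]octan-1-one, via Grignard reagent 21 (not isolated)
Conditions: Mg, THF, rt; then 20, THF, −20 → 0 °C
Reagents that add atoms: none
Why: In the Weinreb ketone synthesis the Grignard adduct is held as a chelated tetrahedral intermediate and gives the ketone only on work-up (forming the C3–C4 bond), and at this temperature the C2 centre should not be enolised.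

**Step 11**
Reactants: 22 (5S)-1-[(4S)-2,2-dimethyl-1,3-dioxolan-4-yl]-5-methyl-8-[(2S)-2,6,6-trimethyloxan-2-yl]octan-1-one
Product: 23 (4R)-2,2-dimethyl-4-{(6R)-6-methyl-9-[(2S)-2,6,6-trimethyloxan-2-yl]non-1-en-2-yl}-1,3-dioxolane
Conditions: Cp2TiMe2, toluene, 65 °C, dark
Reagents that add atoms: dimethyltitanocene, C[Ti](C)(C1C=CC=C1)C1C=CC=C1
Why: In the Petasis methylenation the titanium methylidene formed on heating converts the ketone into the 1,1-disubstituted alkene without base, so the adjacent acetonide centre should not epimerise (both descriptors change by priority only).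

**Step 12**
Reactants: 23 (4R)-2,2-dimethyl-4-{(6R)-6-methyl-9-[(2S)-2,6,6-trimethyloxan-2-yl]non-1-en-2-yl}-1,3-dioxolane
Product: 24 (2R,7R)-7-methyl-3-methylidene-10-[(2S)-2,6,6-trimethyloxan-2-yl]decane-1,2-diol
Conditions: AcOH/H2O (4:1), 40 °C
Reagents that add atoms: none
Why: Acetal hydrolysis in aqueous acetic acid frees the diol; the acid is too weak to ionise the di-tertiary ether or the allylic alcohol.

**Step 13**
Reactants: 24 (2R,7R)-7-methyl-3-methylidene-10-[(2S)-2,6,6-trimethyloxan-2-yl]decane-1,2-diol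
Product: 25 (2R,7R)-7-methyl-3-methylidene-10-[(2S)-2,6,6-trimethyloxan-2-yl]decane-1,2-diyl diacetate
Conditions: Ac2O, pyridine, DMAP (cat.), CH2Cl2, rt
Reagents that add atoms: acetic anhydride, CC(=O)OC(C)=O
Why: DMAP-catalysed acetylation of the primary and the secondary hydroxyl group should give the diacetate without touching any stereocentre.

**Compound list**

1 | (6R)-8-bromo-2,6-dimethyloct-2-ene [(R)-citronellyl bromide] | CC(C)=CCC[C@@H](C)CCBr | starting material
2 | (2R)-2-methyloxirane [(R)-propylene oxide] | C[C@@H]1CO1 | starting material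
3 | [(3R)-3,7-dimethyloct-6-en-1-yl]magnesium bromide | CC(C)=CCC[C@@H](C)CC[Mg]Br | intermediate
4 | (2R,6S)-6,10-dimethylundec-9-en-2-ol | CC(C)=CCC[C@@H](C)CCC[C@@H](C)O | intermediate
5 | 2,4,6-tri(propan-2-yl)benzoic acid | CC(C)c1cc(C(C)C)c(C(O)=O)c(C(C)C)c1 | starting material
6 | (2S,6S)-6,10-dimethylundec-9-en-2-yl 2,4,6-tri(propan-2-yl)benzoate | CC(C)=CCC[C@@H](C)CCC[C@H](C)OC(=O)c1c(C(C)C)cc(C(C)C)cc1C(C)C | intermediate
7 | (2S,6S)-9-hydroxy-6-methylnonan-2-yl 2,4,6-tri(propan-2-yl)benzoate | OCCC[C@@H](C)CCC[C@H](C)OC(=O)c1c(C(C)C)cc(C(C)C)cc1C(C)C | intermediate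
8 | (2S,6S)-6-methyl-9-{[tri(propan-2-yl)silyl]oxy}nonan-2-yl 2,4,6-tri(propan-2-yl)benzoate | CC(C)[Si](C(C)C)(C(C)C)OCCC[C@@H](C)CCC[C@H](C)OC(=O)c1c(C(C)C)cc(C(C)C)cc1C(C)C | intermediate
9 | dibutyl ethenylboronate | CCCCOB(C=C)OCCCC | starting material
10 | 1-bromo-2-methylprop-1-ene | CC(C)=CBr | starting material
11 | (2S,6S)-2-lithio-6-methyl-9-{[tri(propan-2-yl)silyl]oxy}nonan-2-yl 2,4,6-tri(propan-2-yl)benzoate | CC(C)[Si](C(C)C)(C(C)C)OCCC[C@@H](C)CCC[C@]([Li])(C)OC(=O)c1c(C(C)C)cc(C(C)C)cc1C(C)C | intermediate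
12 | dibutyl [(3R,7S)-3,7-dimethyl-10-{[tri(propan-2-yl)silyl]oxy}dec-1-en-3-yl]boronate | CC(C)[Si](C(C)C)(C(C)C)OCCC[C@@H](C)CCC[C@@](B(OCCCC)OCCCC)(C)C=C | intermediate
13 | dibutyl [(3S,7S)-1-(9-borabicyclo[3.3.1]nonan-9-yl)-3,7-dimethyl-10-{[tri(propan-2-yl)silyl]oxy}decan-3-yl]boronate | CC(C)[Si](C(C)C)(C(C)C)OCCC[C@@H](C)CCC[C@@](B(OCCCC)OCCCC)(C)CCB1C2CCCC1CCC2 | intermediate
14 | [(6R,10S)-2,6,10-trimethyl-13-{[tri(propan-2-yl)silyl]oxy}tridec-2-en-6-yl]boronic acid | CC(C)[Si](C(C)C)(C(C)C)OCCC[C@@H](C)CCC[C@@](B(O)O)(C)CCC=C(C)C | intermediate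
15 | (6S,10S)-2,6,10-trimethyl-13-{[tri(propan-2-yl)silyl]oxy}tridec-2-en-6-ol | CC(C)[Si](C(C)C)(C(C)C)OCCC[C@@H](C)CCC[C@@](O)(C)CCC=C(C)C | intermediate
16 | tri(propan-2-yl){[(4S)-4-methyl-7-[(2S)-2,6,6-trimethyloxan-2-yl]heptyl]oxy}silane | CC(C)[Si](C(C)C)(C(C)C)OCCC[C@@H](C)CCC[C@@]1(C)CCCC(C)(C)O1 | intermediate
17 | (4S)-4-methyl-7-[(2S)-2,6,6-trimethyloxan-2-yl]heptan-1-ol | OCCC[C@@H](C)CCC[C@@]1(C)CCCC(C)(C)O1 | intermediate
18 | (2S)-2-[(4S)-7-bromo-4-methylheptyl]-2,6,6-trimethyloxane | BrCCC[C@@H](C)CCC[C@@]1(C)CCCC(C)(C)O1 | intermediate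
19 | methyl (4S)-2,2-dimethyl-1,3-dioxolane-4-carboxylate | COC(=O)[C@H]1OC(C)(C)OC1 | starting material
20 | (4S)-N-methoxy-N,2,2-trimethyl-1,3-dioxolane-4-carboxamide | CON(C)C(=O)[C@H]1OC(C)(C)OC1 | intermediate
21 | {(4S)-4-methyl-7-[(2S)-2,6,6-trimethyloxan-2-yl]heptyl}magnesium bromide | Br[Mg]CCC[C@@H](C)CCC[C@@]1(C)CCCC(C)(C)O1 | intermediate
22 | (5S)-1-[(4S)-2,2-dimethyl-1,3-dioxolan-4-yl]-5-methyl-8-[(2S)-2,6,6-trimethyloxan-2-yl]octan-1-one | O=C(CCC[C@@H](C)CCC[C@@]1(C)CCCC(C)(C)O1)[C@H]1OC(C)(C)OC1 | intermediate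
23 | (4R)-2,2-dimethyl-4-{(6R)-6-methyl-9-[(2S)-2,6,6-trimethyloxan-2-yl]non-1-en-2-yl}-1,3-dioxolane | C=C(CCC[C@@H](C)CCC[C@@]1(C)CCCC(C)(C)O1)[C@H]1OC(C)(C)OC1 | intermediate
24 | (2R,7R)-7-methyl-3-methylidene-10-[(2S)-2,6,6-trimethyloxan-2-yl]decane-1,2-diol | C=C(CCC[C@@H](C)CCC[C@@]1(C)CCCC(C)(C)O1)[C@H](CO)O | intermediate
25 | (2R,7R)-7-methyl-3-methylidene-10-[(2S)-2,6,6-trimethyloxan-2-yl]decane-1,2-diyl diacetate | C=C(CCC[C@@H](C)CCC[C@@]1(C)CCCC(C)(C)O1)[C@H](COC(C)=O)OC(C)=O | target

**Step count and risks**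

Total step count: 13. Longest linear sequence: 12 (steps 1–8 and 10–13; step 9 makes the side fragment 20).

The three steps most likely to fail are steps 5, 6 and 11, in this order.

Step 5: the later stages of the one-flask sequence may stall. Residual diamine and lithium salts can bind 9-BBN-H, the tertiary allylboronate 12 can lose boron by protonolysis with allylic shift before it is hydroborated, and 1,2-migration of the hindered boronate complex may stay incomplete. The fallback sets out from 8 and comes back at 15. Compound 8 is lithiated as before but trapped with 5,5-dimethyl-2-(4-methylpent-3-en-1-yl)-1,3,2-dioxaborinane F1, made beforehand from 5-bromo-2-methylpent-2-ene (Mg; B(OMe)3; neopentyl glycol). The union then is a two-component lithiation–borylation with an unhindered primary alkylboronate, and the C4′–C5′ bond is bought in with the boron partner. Warming to 45 °C should give 2-[(6R,10S)-2,6,10-trimethyl-13-{[tri(propan-2-yl)silyl]oxy}tridec-2-en-6-yl]-5,5-dimethyl-1,3,2-dioxaborinane F2, and H2O2/NaOH oxidises it to 15.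

Step 6: ring closure may take the wrong regiochemical course (kinetic 5-exo attack of oxygen at C5′ to an oxolane) or stay incomplete because mercuration is reversible, and the liberated CF3CO2H may begin to cleave the silyl ether. The fallback sets out from 15 and comes back at 16. It is a hydrogen-atom-transfer hydroalkoxylation with the cobalt complex Co(salen) (divalent cobalt, catalytic), N-fluoro-2,4,6-trimethylpyridinium tetrafluoroborate and PhSiH3. Hydrogen is delivered to C5′, the tertiary C6′ radical is oxidised to the cation and captured by the C2′ hydroxyl, so the regiochemistry is fixed by the mechanism and no electrophilic metal salt is needed. This fallback makes no new compound (F0).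

Step 11: the thermal methylenation of the hindered α-alkoxy ketone may be slow, so that enolisation towards C2 (epimerisation) or opening of the acetonide by β-elimination competes. The fallback sets out from 22 and comes back at 23, as a Peterson olefination in two operations. Me3SiCH2Li with CeCl3 (THF, −78 °C) should add to the ketone without enolisation and give (2RS,6R)-2-[(4S)-2,2-dimethyl-1,3-dioxolan-4-yl]-6-methyl-9-[(2S)-2,6,6-trimethyloxan-2-yl]-1-(trimethylsilyl)nonan-2-ol F3 as both epimers at the new carbinol carbon. KH (THF, 0 °C) then eliminates the silanolate from either epimer to give 23.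

**Further compounds**

F1 | step 5 | 5,5-dimethyl-2-(4-methylpent-3-en-1-yl)-1,3,2-dioxaborinane | CC(C)=CCCB1OCC(C)(C)CO1
F2 | step 5 | 2-[(6R,10S)-2,6,10-trimethyl-13-{[tri(propan-2-yl)silyl]oxy}tridec-2-en-6-yl]-5,5-dimethyl-1,3,2-dioxaborinane | CC(C)[Si](C(C)C)(C(C)C)OCCC[C@@H](C)CCC[C@@](B1OCC(C)(C)CO1)(C)CCC=C(C)C
F0 | step 6 | none | none
F3 | step 11 | (2RS,6R)-2-[(4S)-2,2-dimethyl-1,3-dioxolan-4-yl]-6-methyl-9-[(2S)-2,6,6-trimethyloxan-2-yl]-1-(trimethylsilyl)nonan-2-ol | C[Si](C)(C)CC(O)(CCC[C@@H](C)CCC[C@@]1(C)CCCC(C)(C)O1)[C@H]1OC(C)(C)OC1
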